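All runs are simulated with made-up constants, and the scatter is random.

The delta run, with starting material in excess of coupling partner, reads 41 % target at 0.833 h, 46 % at 1.50 h and 37 % at 10.0 h, each reading good to 1.5 percentage points. Its target thus rises quickly and then sinks slowly, so a reversible join is not the whole story and something else drains the flask. The quick rise is read here as starting material S and coupling partner C joining to target T at rate k_f[S][C], while T falls apart at rate k_b[T].

| flask | starting material | coupling partner | remark | time |
|---|---|---|---|---|
| epsilon | 27 mM | 27 mM | the very flask that is asked about, followed so far |  |
| delta | 40 mM | 27 mM | run made earlier |  |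
| flask | 27 mM | 27.0 mM |  | 8.0 d |

| epsilon: time / h | epsilon: target / % | delta: time / h | delta: target / % |
|---|---|---|---|
| 40.0 | 28 | 0.833 | 41 |
| 72.0 | 23 | 1.50 | 46 |
| 120 | 21 | 3.00 | 39 |
| 144 | 20 | 5.00 | 37 |
| 192 | 16 | 10.0 | 37 |

(readings scatter by 1.5 percentage points)

- west: at 8.0 d take out 90 % of the target then present, then wait 2.5 d
- east: at 8.0 d add starting material, 50.0 % of the amount charged, then wait 2.5 d
- south-west: change nothing and wait 2.5 d more
- north: at 8.0 d add coupling partner, 50.0 % of the amount charged, then wait 2.5 d

- removed target is counted in
- additions bring no volume worth counting

- target, in percent of the starting material first charged, at 8.0 d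
- the remedy with the largest gain of target, or "none" below 2 percentage points (west / east / south-west / north / none)
- target present, with what was taken out counted in, in percent of the starting material first charged, after west
- target present, with what was taken out counted in, in percent of the starting material first charged, after east

If the join keeps up with the slow drain, those two rates stay nearly equal, and dividing one by the other removes time and leaves [T]/[S] ≈ (k_f/k_b)[C]. The ratio R = [T]/[S] is therefore a gauge of free coupling partner. Counting starting material not in target as free, delta gives R = 0.587, with free C no higher than 12.2 mM. The epsilon flask, read at 192 h, which is the asked time, gives R = 0.190.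

Scaling by the gauge gives an estimated ceiling on free coupling partner in the epsilon flask at that time, 3.96 mM, which carries the scatter of the readings. Target there holds 4.32 mM, so at least 18.7 mM of coupling partner has gone elsewhere, which makes it the limiting reagent.

This reckoning takes 16 % for the target now. West and east both draw on free coupling partner below that ceiling, whereas north brings 13.5 mM, more than the ceiling, so the choice here is north.

The forecast gives 17.5 % now, 22.5 % after west and 22 % after east, and it names west: “West is the best bet, but this is tentative.”

The flask gives 16.1 %. Its best remedy is north, gaining 9 points against 4.7 points for west. The counted totals are 20.8 % after west and 15.9 % after east.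

    starting material + coupling partner ⇌ target (K = 200 M⁻¹, k = 59.1 M⁻¹ h⁻¹)
    2 coupling partner → side product (k = 9.14 M⁻¹ h⁻¹)
    target ⇌ isomer of the product (K = 0.329, k = 0.0982 h⁻¹)

In this flask at 192 h, the joining of starting material and coupling partner relaxes with a half-life of 0.431 h, far shorter than the 105 h of the slowest mode. Free coupling partner there stands at 1.01 mM, below the ceiling of 3.96 mM. The neighbour charged with 6.8 mM of coupling partner has a ratio of target to free starting material 0.607 times that of the flask, and free coupling partner 0.610 times that of the flask.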